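**Plan**
The target, oxacyclohentriacontan-2-one (triacontan-30-olide, C30H58O2), is a single 31-membered ring: the lactone link C1(=O)–O–C30 plus 29 bare CH2 groups, C2–C30 (carbons counted from the carbonyl).
Feature used: no atom from C2 to C30 carries a substituent, so C16–C19 can be held temporarily as the conjugated diyne C16≡C17–C18≡C19. Its central sp–sp bond C17–C18 is then a ring bond that oxidative alkyne coupling can make.
Cuts, in retrosynthetic order: saturation at C16–C19 undone; ring bond C17–C18; acyl bond C1–O; the sp3–sp bonds C15–C16 and C19–C20 (primary bromide plus acetylide); C15–Br back to the C15–O bond of the 16-membered ω-pentadecalactone.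
Forward: C15 + C2 gives the C1–C17 alkynoic acid and C11 + C2 gives the C18–C30 alkynol. Esterification links them into an open-chain C30 diyne ester, the only ring then closes at C17–C18, and hydrogenation removes the four sp carbons.
Stereochemistry: the target holds no stereocentre and no C=C bond, so nothing has to be set, relayed or protected.

Key step: step 5

Assumption: the copper acetylides that carry step 5 are aggregated species of no single fixed composition, so they are treated in the mechanism of that step and not numbered; salts 5 and 9 are drawn with the alkyne C–H intact although excess 3 may lithiate it reversibly.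

Step 1
Reactants: 1 ω-pentadecalactone (oxacyclohexadecan-2-one)
Product: 2 15-bromopentadecanoic acid
Conditions: HBr (33% in AcOH), conc. H2SO4 (cat.), 90 °C; ice-water; recrystallisation (hexane)
Reagents that add atoms: hydrogen bromide, Br
Why: Acidolytic lactone opening, in which the protonated ester (or the hydroxy acid and acetate in equilibrium with it) undergoes SN2 attack of bromide at the unhindered primary O–CH2 carbon C15; this is the standard way from ω-lactones and ω-hydroxy acids to ω-bromo acids, and the liberated CO2H is inert to HBr.

Step 2
Reactants: 2 15-bromopentadecanoic acid; 3 lithium acetylide–ethylenediamine complex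
Product: 6 heptadec-16-ynoic acid, via lithium 15-bromopentadecanoate 4 (not isolated), via lithium heptadec-16-ynoate 5 (not isolated)
Conditions: 3 (3 equiv), DMSO, 15 °C → rt; then 1 M HCl
Reagents that add atoms: lithium acetylide–ethylenediamine complex 3, [Li]C#C.NCCN
Why: SN2 alkylation of an acetylide, in which the first equivalent of 3 only removes the carboxyl proton (4), the carboxylate is not attacked by the carbanion, and a further equivalent displaces the primary bromide in the dipolar aprotic medium to form C15–C16, as is routine for ω-alkynyl fatty acids.

Step 3
Reactants: 7 11-bromoundecan-1-ol; 3 lithium acetylide–ethylenediamine complex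
Product: 10 tridec-12-yn-1-ol, via lithium 11-bromoundecan-1-olate 8 (not isolated), via lithium tridec-12-yn-1-olate 9 (not isolated)
Conditions: 3 (2.5 equiv), DMSO, 15 °C → rt; then 1 M HCl
Reagents that add atoms: lithium acetylide–ethylenediamine complex 3, [Li]C#C.NCCN
Why: The same SN2 acetylide alkylation, now forming C19–C20; one equivalent of 3 is spent on the hydroxyl proton, and the softer, more nucleophilic acetylide, kept in excess, should outrun the alkoxide at the primary bromide.

Step 4
Reactants: 6 heptadec-16-ynoic acid; 10 tridec-12-yn-1-ol
Product: 12 tridec-12-yn-1-yl heptadec-16-ynoate, via O-acylisourea 11 (not isolated)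
Conditions: DCC (1.1 equiv), DMAP (0.1 equiv), CH2Cl2, 0 °C → rt; filtration, SiO2
Reagents that add atoms: none
Why: Steglich esterification, in which DCC activates 6 as O-acylisourea 11 and DMAP relays the acyl group to the unhindered primary alcohol under essentially neutral conditions that leave both terminal alkynes untouched.

Step 5
Reactants: 12 tridec-12-yn-1-yl heptadec-16-ynoate
Product: 13 oxacyclohentriaconta-17,19-diyn-2-one
Conditions: Cu(OAc)2 (10 equiv), pyridine, N2, 60 °C, 12 in pyridine added by syringe pump over 24 h (final ca. 1 mM), then 2 h; evaporation, Et2O / 1 M HCl / aq. EDTA washes, SiO2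
Reagents that add atoms: none
Why: Eglinton coupling: acetate and pyridine assist the metallation of both terminal C–H bonds at divalent copper, the two alkynyl ligands meet in a dicopper assembly, and C17 and C18 are joined while two divalent copper centres each accept one electron and leave as monovalent copper (CuOAc) beside two AcOH. The nearest known reaction type is the high-dilution Eglinton or Glaser cyclisation of α,ω-diynes, which has been used on ester-linked diynes to reach macrocyclic 1,3-diyne lactones. The one ring closes end to end as a 31-membered ring through an sp–sp bond, both triple bonds ending up endocyclic, and the stiff six-carbon rod C15–C20 is spanned by 25 flexible ring atoms, so the closure costs no strain. No stereocentre arises. The selectivity required is ring closure against intermolecular coupling: 12 owns exactly two alkynes, so any intramolecular event can only give C17–C18, and syringe-pump addition into a large excess of the oxidant should keep the standing concentration of free 12 below the effective molarity of the closure. The ester, the only other functional group, is indifferent to Cu(OAc)2 in pyridine, and the coupling is irreversible, so the monomeric ring should persist once formed.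

Step 6
Reactants: 13 oxacyclohentriaconta-17,19-diyn-2-one
Product: 14 oxacyclohentriacontan-2-one (target)
Conditions: H2 (1 atm), 10% Pd/C, EtOAc–THF, rt; filtration through Celite
Reagents that add atoms: none
Why: Heterogeneous catalytic hydrogenation, in which the unhindered conjugated diyne should take up four equivalents of H2 and pass through enyne and diene stages to the tetramethylene unit C16–C19; the ester C–O bonds lie far from the unsaturation (never allylic or propargylic) and so are safe from hydrogenolysis.

**Compound list**
1 | ω-pentadecalactone (oxacyclohexadecan-2-one) | O=C1CCCCCCCCCCCCCCO1 | starting material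
2 | 15-bromopentadecanoic acid | OC(=O)CCCCCCCCCCCCCCBr | intermediate
3 | lithium acetylide–ethylenediamine complex | [Li]C#C.NCCN | starting material
4 | lithium 15-bromopentadecanoate | [Li+].[O-]C(=O)CCCCCCCCCCCCCCBr | intermediate
5 | lithium heptadec-16-ynoate | [Li+].[O-]C(=O)CCCCCCCCCCCCCCC#C | intermediate
6 | heptadec-16-ynoic acid | OC(=O)CCCCCCCCCCCCCCC#C | intermediate
7 | 11-bromoundecan-1-ol | OCCCCCCCCCCCBr | starting material
8 | lithium 11-bromoundecan-1-olate | [Li+].[O-]CCCCCCCCCCCBr | intermediate
9 | lithium tridec-12-yn-1-olate | [Li+].[O-]CCCCCCCCCCCC#C | intermediate
10 | tridec-12-yn-1-ol | OCCCCCCCCCCCC#C | intermediate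
11 | N,N'-dicyclohexyl-O-(heptadec-16-ynoyl)isourea (O-acylisourea) | C#CCCCCCCCCCCCCCCC(=O)OC(=NC1CCCCC1)NC1CCCCC1 | intermediate
12 | tridec-12-yn-1-yl heptadec-16-ynoate | C#CCCCCCCCCCCCCCCC(=O)OCCCCCCCCCCCC#C | intermediate
13 | oxacyclohentriaconta-17,19-diyn-2-one | O=C1CCCCCCCCCCCCCCC#CC#CCCCCCCCCCCCO1 | intermediate
14 | oxacyclohentriacontan-2-one | O=C1CCCCCCCCCCCCCCCCCCCCCCCCCCCCCO1 | target

**Step count**
Total step count: 6.
Longest linear sequence: 5 steps (steps 1, 2, 4, 5 and 6, from 1 to 14).

**Steps most likely to fail**

Step 5. Intermolecular coupling may overtake ring closure, so that linear oligomers and larger cyclic oligomers consume the diyne ester.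
- The fallback makes C17–C18 between the two fragments before any ring exists and closes the ring at the acyl C1–O bond instead. It sets out from 10 and 6.
- Bromination of the alkyne terminus of 10 (NBS, AgNO3 cat., acetone) should give 13-bromotridec-12-yn-1-ol F1.
- Cadiot–Chodkiewicz cross-coupling of F1 with 6 (CuCl cat., NH2OH·HCl, n-BuNH2, MeOH–THF–H2O), a reaction that tolerates free acids and alcohols, should give 30-hydroxytriaconta-16,18-diynoic acid F2.
- Shiina macrolactonisation of F2 (2-methyl-6-nitrobenzoic anhydride, DMAP, CH2Cl2, slow addition) comes back to the route at 13.

Step 2. The lithium soap 4 may separate from DMSO as a gel, which slows the substitution and lets E2 loss of HBr take over.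
- The fallback moves the displacement to the alcohol oxidation level. It sets out from 2.
- Chemoselective reduction of the acid (BH3·THF, 0 °C → rt) should give 15-bromopentadecan-1-ol F3.
- Alkylation of 3 with F3 in DMSO should give heptadec-16-yn-1-ol F4.
- Jones oxidation of F4 (CrO3, H2SO4, acetone, 0 °C) comes back to the route at 6.

Step 3. O-alkylation by the alkoxide 8 may compete with C-alkylation, and the base may drive the triple bond inward in the amine/DMSO medium.
- The fallback masks the hydroxyl group and uses a silyl-capped acetylide free of ethylenediamine. It sets out from 7.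
- Silylation (TBSCl, imidazole, CH2Cl2) should give [(11-bromoundecyl)oxy](tert-butyl)dimethylsilane F5.
- Alkylation of Me3SiC≡CLi (from Me3SiC≡CH and n-BuLi) with F5 in THF–DMPU, −78 °C → rt, should give tert-butyldimethyl{[13-(trimethylsilyl)tridec-12-yn-1-yl]oxy}silane F6.
- Removal of both silyl groups in one operation (TBAF, THF) comes back to the route at 10.

**Further compounds**
F1 | step 5 | 13-bromotridec-12-yn-1-ol | OCCCCCCCCCCCC#CBr
F2 | step 5 | 30-hydroxytriaconta-16,18-diynoic acid | OC(=O)CCCCCCCCCCCCCCC#CC#CCCCCCCCCCCCO
F3 | step 2 | 15-bromopentadecan-1-ol | OCCCCCCCCCCCCCCCBr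
F4 | step 2 | heptadec-16-yn-1-ol | OCCCCCCCCCCCCCCCC#C
F5 | step 3 | [(11-bromoundecyl)oxy](tert-butyl)dimethylsilane | CC(C)(C)[Si](C)(C)OCCCCCCCCCCCBr
F6 | step 3 | tert-butyldimethyl{[13-(trimethylsilyl)tridec-12-yn-1-yl]oxy}silane | CC(C)(C)[Si](C)(C)OCCCCCCCCCCCC#C[Si](C)(C)C
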